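Ring B (C5–C10, eremophilane numbering; ring A is C1–C5/C10) is a cross-conjugated cyclohexadienone-type ring that quaternary C5 keeps from aromatising and that carries carbon on C7, next to the C8 carbonyl. It is therefore not closed as a six-membered ring: a cyclopentenone C5–C6–C8–C9–C10 is fused to ring A first, and its cross-conjugated silyl dienol ether takes up dibromocarbene across C6=C8; opening of the dibromocyclopropane inserts C7 and leaves a 7-bromo dienone, whose bromine brings in the isopropylidene carbons. Ring A comes from (S)-carvone, whose isopropenyl group sets C4 and C5 and is then excised to give C1=C2.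

Key step: step 8

Remark: as read from the SMILES, the C3 ester oxygen, the C4 methyl and the C5 methyl lie on one face of ring A (3S,4R,5R in eremophilane numbering), and the acid is (2E,4E,6S); atom labels C1–C13 in the Why lines are eremophilane labels.

Step 1
Reactants: 1 (S)-(+)-carvone; 2 propargyl bromide
Product: 4 (2R,3S,5S)-2,3-dimethyl-5-(prop-1-en-2-yl)-2-(prop-2-yn-1-yl)cyclohexan-1-one, via lithium enolate 3 (not isolated)
Conditions: Me2CuLi, Et2O, 0 °C; then 2, DMPU, THF, −20 °C to rt
Reagents that add atoms: lithium dimethylcuprate, [Li+].C[Cu-]C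
Why: Tandem cuprate conjugate addition–enolate alkylation, in which the methyl adds axially to the β-carbon anti to the isopropenyl group (sets C4) and the regiodefined enolate is propargylated on the face opposite the new axial methyl (sets quaternary C5 with the two methyls cis).

Step 2
Reactants: 4
Product: 6 (5S,6R)-5,6-dimethyl-6-(prop-2-yn-1-yl)cyclohex-2-en-1-one, via methoxy hydroperoxide 5 (not isolated)
Conditions: O3, CH2Cl2/MeOH, −78 °C; then Cu(OAc)2·H2O, FeSO4·7H2O, −78 °C to rt
Reagents that add atoms: none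
Why: Ozonolysis of the 1,1-disubstituted alkene (the alkyne reacts far more slowly) gives the α-methoxy hydroperoxide, Fe(II) reduction of which triggers alkoxy-radical β-scission with loss of methyl acetate, and Cu(II) oxidises the ring radical to the alkene in conjugation with the ketone (dealkenylative dehydrogenation); only the excised stereocentre is lost.

Step 3
Reactants: 6
Product: 7 tert-butyl{[(5S,6R)-5,6-dimethyl-6-(prop-2-yn-1-yl)cyclohexa-1,3-dien-1-yl]oxy}dimethylsilane
Conditions: TBSOTf, Et3N, CH2Cl2, 0 °C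
Reagents that add atoms: tert-butyldimethylsilyl trifluoromethanesulfonate, CC(C)(C)[Si](C)(C)OS(=O)(=O)C(F)(F)F
Why: Soft enolisation can only remove a γ-hydrogen because the α′-carbon is quaternary, so the linear 1-siloxy-1,3-diene should form regiospecifically.

Step 4
Reactants: 7
Product: 9 (4R,5R,6R)-4-hydroxy-5,6-dimethyl-6-(prop-2-yn-1-yl)cyclohex-2-en-1-one, via silyloxy epoxide 8 (not isolated)
Conditions: mCPBA, NaHCO3, CH2Cl2, −20 °C; then aq. citric acid
Reagents that add atoms: 3-chloroperbenzoic acid, OOC(=O)c1cccc(Cl)c1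
Why: Vinylogous Rubottom oxidation, in which the peracid epoxidises the distal double bond of the dienol ether from the face opposite the two cis methyl groups and the epoxide collapses to the γ-hydroxy enone, so the new carbinol centre (C3) is expected trans to the methyls.

Step 5
Reactants: 9
Product: 10 (4R,5R,6R)-4-[(tert-butyldimethylsilyl)oxy]-5,6-dimethyl-6-(prop-2-yn-1-yl)cyclohex-2-en-1-one
Conditions: TBSCl, imidazole, DMF, rt
Reagents that add atoms: tert-butyldimethylsilyl chloride, CC(C)(C)[Si](C)(C)Cl
Why: Standard silylation of the secondary allylic alcohol, which keeps the hydroxyl from adding to the gold-activated alkyne and carries it through the base and carbene steps.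

Step 6
Reactants: 10
Product: 12 (6R,7R,7aR)-6-[(tert-butyldimethylsilyl)oxy]-7,7a-dimethyl-1,6,7,7a-tetrahydro-2H-inden-2-one, via diketone 11 (not isolated)
Conditions: (IPr)AuCl (2 mol %), AgSbF6 (2 mol %), 1,4-dioxane/H2O, 60 °C; then KOH (cat.), MeOH, 0 °C to rt
Reagents that add atoms: water, O
Why: Markovnikov gold-catalysed alkyne hydration gives the methyl ketone, whose enolate closes the five-membered ring on the ring carbonyl (C10) and dehydrates irreversibly (intramolecular aldol condensation of a 1,4-diketone to a cyclopentenone), without touching a stereocentre.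

Step 7
Reactants: 12
Product: 13 {[(6R,7R,7aS)-6-[(tert-butyldimethylsilyl)oxy]-7,7a-dimethyl-7,7a-dihydro-6H-inden-2-yl]oxy}trimethylsilane
Conditions: LDA, THF, −78 °C; then TMSCl, Et3N
Reagents that add atoms: chlorotrimethylsilane, C[Si](C)(C)Cl
Why: Kinetic deprotonation of the dienone at the α′-methylene (C6) and O-silylation give the cross-conjugated 2-siloxycyclopenta-1,3-diene, which the quaternary C5 protects from 1,5-hydrogen shifts.

Step 8
Reactants: 13
Product: 15 (4aS,5R,6R)-3-bromo-6-[(tert-butyldimethylsilyl)oxy]-4a,5-dimethyl-5,6-dihydronaphthalen-2(4aH)-one, via dibromocyclopropane 14 (not isolated)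
Conditions: CHBr3, KOtBu, pentane, −30 °C to rt
Reagents that add atoms: bromoform, BrC(Br)Br
Why: Dibromocarbene, formed by α-elimination from bromoform, adds in a [2+1] step to the most electron-rich double bond of 13, the silyl enol ether C6=C8, to give 14; its cyclopropane then undergoes the thermally allowed disrotatory two-electron electrocyclic opening to a 2-bromoallyl cation with loss of bromide, which breaks the old C6–C8 bond so that the carbene carbon becomes C7 of a six-membered ring, and transfer of the trimethylsilyl group to bromide releases the C8 ketone. The closest known reaction type is the one-carbon ring expansion of cyclic silyl enol ethers with dihalocarbenes to 2-halocycloalk-2-enones (related to the carbene ring expansion of cyclopentadienes and indenes to six-membered aromatics). No ring is closed end to end: ring B arises by enlargement of the five-membered ring to six atoms (cyclopropanation, then electrocyclic ring opening). No stereocentre is formed and C3, C4 and C5 are not involved. The step needs chemoselectivity for C6=C8 over C9=C10 and C1=C2, which the siloxy donor secures, and it needs the product to stop at the dienone, which the quaternary C5 secures by blocking aromatisation.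

Step 9
Reactants: 15; 16 isopropenylboronic acid pinacol ester
Product: 17 (4aR,5R,6R)-6-[(tert-butyldimethylsilyl)oxy]-4a,5-dimethyl-3-(prop-1-en-2-yl)-5,6-dihydronaphthalen-2(4aH)-one
Conditions: Pd(dppf)Cl2 (5 mol %), K3PO4, 1,4-dioxane/H2O, 60 °C
Reagents that add atoms: none
Why: Suzuki–Miyaura coupling of the α-bromo enone, an activated vinyl bromide for oxidative addition, attaches C11–C13 to C7 as an isopropenyl group.

Step 10
Reactants: 17
Product: 19 (4aR,5R,6R)-6-[(tert-butyldimethylsilyl)oxy]-4a,5-dimethyl-3-(propan-2-ylidene)-4,4a,5,6-tetrahydronaphthalen-2(3H)-one, via deconjugated ketone 18 (not isolated)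
Conditions: L-Selectride, THF, −78 °C; then aq. NH4Cl; then DBU (cat.), CH2Cl2, rt
Reagents that add atoms: none
Why: Conjugate hydride addition should go to C6, the only β-carbon of the cross-conjugated dienone that bears hydrogen (as in the selective reduction of the less substituted double bond of cyclohexa-2,5-dienones), and base then moves the isopropenyl double bond into conjugation as the tetrasubstituted isopropylidene ketone.

Step 11
Reactants: 19
Product: 20 (4aR,5R,6R)-6-hydroxy-4a,5-dimethyl-3-(propan-2-ylidene)-4,4a,5,6-tetrahydronaphthalen-2(3H)-one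
Conditions: HF·pyridine, pyridine, THF, 0 °C to rt
Reagents that add atoms: none
Why: Buffered fluoride desilylation removes the silyl ether without exposing the base-sensitive trienone to alkoxide.

Step 12
Reactants: 21 (S)-2-methylbutan-1-ol
Product: 22 (S)-2-methylbutanal
Conditions: TEMPO (cat.), PhI(OAc)2, CH2Cl2, 0 °C to rt; used as a solution
Reagents that add atoms: none
Why: Oxoammonium-mediated oxidation stops at the aldehyde under near-neutral conditions, so the α-stereocentre should not epimerise.

Step 13
Reactants: 22; 23 triethyl (E)-4-phosphonocrotonate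
Product: 24 ethyl (2E,4E,6S)-6-methylocta-2,4-dienoate
Conditions: 23, LiHMDS, THF, −78 °C; then 22, −78 to 0 °C
Reagents that add atoms: none
Why: Vinylogous Horner–Wadsworth–Emmons olefination with a stabilised phosphonate anion gives the (2E,4E)-dienoate, and the low temperature protects the α-stereocentre of the aldehyde.

Step 14
Reactants: 24
Product: 25 (2E,4E,6S)-6-methylocta-2,4-dienoic acid
Conditions: LiOH, THF/H2O, rt; then 1 M HCl
Reagents that add atoms: lithium hydroxide, [Li+].[OH-]
Why: Saponification of the ethyl ester, under which the non-acidic C6 stereocentre and the diene geometry are retained.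

Step 15
Reactants: 20; 25
Product: 26 (4aR,5R,6S)-6-hydroxy-4a,5-dimethyl-3-(propan-2-ylidene)-4,4a,5,6-tetrahydronaphthalen-2(3H)-one (2E,4E,6S)-6-methylocta-2,4-dienoate (target)
Conditions: PPh3, DIAD, toluene, 0 °C to rt
Reagents that add atoms: none
Why: Mitsunobu esterification, in which the carboxylate displaces the allylic alkoxyphosphonium by SN2 with inversion, turning the trans carbinol (C3) into the ester that is cis to both methyl groups.

Compound list
1 | (S)-(+)-carvone, (5S)-2-methyl-5-(prop-1-en-2-yl)cyclohex-2-en-1-one | CC1=CC[C@@H](CC1=O)C(C)=C | starting material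
2 | propargyl bromide (3-bromoprop-1-yne) | BrCC#C | starting material
3 | lithium (3S,5S)-2,3-dimethyl-5-(prop-1-en-2-yl)cyclohex-1-en-1-olate | [Li+].[O-]C1=C(C)[C@@H](C)C[C@H](C(C)=C)C1 | intermediate
4 | (2R,3S,5S)-2,3-dimethyl-5-(prop-1-en-2-yl)-2-(prop-2-yn-1-yl)cyclohexan-1-one | O=C1C[C@@H](C(C)=C)C[C@H](C)[C@@]1(C)CC#C | intermediate
5 | (2R,3S,5S)-5-(1-hydroperoxy-1-methoxyethyl)-2,3-dimethyl-2-(prop-2-yn-1-yl)cyclohexan-1-one (both epimers at the peroxy carbon) | O=C1C[C@@H](C(C)(OC)OO)C[C@H](C)[C@@]1(C)CC#C | intermediate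
6 | (5S,6R)-5,6-dimethyl-6-(prop-2-yn-1-yl)cyclohex-2-en-1-one | O=C1C=CC[C@H](C)[C@@]1(C)CC#C | intermediate
7 | tert-butyl{[(5S,6R)-5,6-dimethyl-6-(prop-2-yn-1-yl)cyclohexa-1,3-dien-1-yl]oxy}dimethylsilane | CC(C)(C)[Si](C)(C)OC1=CC=C[C@H](C)[C@@]1(C)CC#C | intermediate
8 | 3,4-epoxide of 7, oxirane on the face opposite the two methyl groups | CC(C)(C)[Si](C)(C)OC1=C[C@H]2O[C@H]2[C@H](C)[C@@]1(C)CC#C | intermediate
9 | (4R,5R,6R)-4-hydroxy-5,6-dimethyl-6-(prop-2-yn-1-yl)cyclohex-2-en-1-one (hydroxyl trans to the cis methyl pair) | O=C1C=C[C@@H](O)[C@H](C)[C@@]1(C)CC#C | intermediate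
10 | (4R,5R,6R)-4-[(tert-butyldimethylsilyl)oxy]-5,6-dimethyl-6-(prop-2-yn-1-yl)cyclohex-2-en-1-one | O=C1C=C[C@@H](O[Si](C)(C)C(C)(C)C)[C@H](C)[C@@]1(C)CC#C | intermediate
11 | (4R,5R,6R)-4-[(tert-butyldimethylsilyl)oxy]-5,6-dimethyl-6-(2-oxopropyl)cyclohex-2-en-1-one | O=C1C=C[C@@H](O[Si](C)(C)C(C)(C)C)[C@H](C)[C@@]1(C)CC(C)=O | intermediate
12 | (6R,7R,7aR)-6-[(tert-butyldimethylsilyl)oxy]-7,7a-dimethyl-1,6,7,7a-tetrahydro-2H-inden-2-one | CC(C)(C)[Si](C)(C)O[C@@H]1C=CC2=CC(=O)C[C@]2(C)[C@H]1C | intermediate
13 | {[(6R,7R,7aS)-6-[(tert-butyldimethylsilyl)oxy]-7,7a-dimethyl-7,7a-dihydro-6H-inden-2-yl]oxy}trimethylsilane | CC(C)(C)[Si](C)(C)O[C@@H]1C=CC2=CC(O[Si](C)(C)C)=C[C@]2(C)[C@H]1C | intermediate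
14 | dibromocarbene adduct of 13 across the siloxy-bearing double bond (gem-dibromocyclopropane; either face, both converge) | CC(C)(C)[Si](C)(C)O[C@@H]1C=CC2=CC3(O[Si](C)(C)C)C(Br)(Br)C3[C@]2(C)[C@H]1C | intermediate
15 | (4aS,5R,6R)-3-bromo-6-[(tert-butyldimethylsilyl)oxy]-4a,5-dimethyl-5,6-dihydronaphthalen-2(4aH)-one | CC(C)(C)[Si](C)(C)O[C@@H]1C=CC2=CC(=O)C(Br)=C[C@]2(C)[C@H]1C | intermediate
16 | isopropenylboronic acid pinacol ester | CC(=C)B1OC(C)(C)C(C)(C)O1 | starting material
17 | (4aR,5R,6R)-6-[(tert-butyldimethylsilyl)oxy]-4a,5-dimethyl-3-(prop-1-en-2-yl)-5,6-dihydronaphthalen-2(4aH)-one | CC(C)(C)[Si](C)(C)O[C@@H]1C=CC2=CC(=O)C(C(C)=C)=C[C@]2(C)[C@H]1C | intermediate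
18 | (4aR,5R,6R)-6-[(tert-butyldimethylsilyl)oxy]-4a,5-dimethyl-3-(prop-1-en-2-yl)-4,4a,5,6-tetrahydronaphthalen-2(3H)-one (both C3 epimers) | CC(C)(C)[Si](C)(C)O[C@@H]1C=CC2=CC(=O)C(C(C)=C)C[C@]2(C)[C@H]1C | intermediate
19 | (4aR,5R,6R)-6-[(tert-butyldimethylsilyl)oxy]-4a,5-dimethyl-3-(propan-2-ylidene)-4,4a,5,6-tetrahydronaphthalen-2(3H)-one | CC(C)(C)[Si](C)(C)O[C@@H]1C=CC2=CC(=O)C(=C(C)C)C[C@]2(C)[C@H]1C | intermediate
20 | (4aR,5R,6R)-6-hydroxy-4a,5-dimethyl-3-(propan-2-ylidene)-4,4a,5,6-tetrahydronaphthalen-2(3H)-one | O[C@@H]1C=CC2=CC(=O)C(=C(C)C)C[C@]2(C)[C@H]1C | intermediate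
21 | (S)-2-methylbutan-1-ol | CC[C@H](C)CO | starting material
22 | (S)-2-methylbutanal | CC[C@H](C)C=O | intermediate
23 | triethyl (E)-4-phosphonocrotonate | CCOC(=O)/C=C/CP(=O)(OCC)OCC | starting material
24 | ethyl (2E,4E,6S)-6-methylocta-2,4-dienoate | CC[C@H](C)/C=C/C=C/C(=O)OCC | intermediate
25 | (2E,4E,6S)-6-methylocta-2,4-dienoic acid | CC[C@H](C)/C=C/C=C/C(=O)O | intermediate
26 | (4aR,5R,6S)-4a,5-dimethyl-2-oxo-3-(propan-2-ylidene)-2,3,4,4a,5,6-hexahydronaphthalen-6-yl (2E,4E,6S)-6-methylocta-2,4-dienoate | CC[C@H](C)/C=C/C=C/C(=O)O[C@H]1C=CC2=CC(=O)C(=C(C)C)C[C@]2(C)[C@H]1C | target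

Total step count: 15 (11 to alcohol 20, 3 to acid 25, 1 coupling). Longest linear sequence: 12 steps (steps 1–11 and 15, from (S)-carvone).

Steps most likely to fail

Step 8 (key step). The carbene may add unselectively to the other double bonds, tert-butoxide may cleave the silyl enol ether before cyclopropanation, or the adduct may not open cleanly. The fallback sets out from 13 and comes back at 19. Simmons–Smith cyclopropanation (Et2Zn, CH2I2) of 13 would give the siloxycyclopropane F1. FeCl3 in DMF would open it by one-electron oxidation and β-scission of the internal bond (Ito–Saegusa ring expansion, again five to six atoms) to the β-chloro ketone F2, and NaOAc in MeOH would eliminate HCl to the unbrominated cross-conjugated dienone F3. Conjugate reduction with L-Selectride and trapping of the enolate with acetone (ZnCl2) would give the aldol F4, whose dehydration (TsOH cat., benzene) would give 19, so that steps 9 and 10 are bypassed.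

Step 4. The peracid may attack the α-carbon of the dienol ether instead of the γ-terminus, or the facial selectivity may be poor. The fallback sets out from 7 and comes back at 9. Sensitised photooxygenation (O2, hν, tetraphenylporphyrin, CH2Cl2, −78 °C) would add singlet oxygen in a [4+2] manner across the diene termini from the face opposite the two methyl groups to give the endoperoxide F5, in which the position of the new C–O bond is fixed by the cycloaddition. Reduction with PPh3 and loss of the silanol from the resulting hemiketal would give 9.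

Step 15. The SN2 displacement may be slow because the carboxylate must enter 1,3-syn to the angular methyl, which would let elimination or SN2′ attack compete; the step also depends on the facial selectivity assumed in step 4. The fallback sets out from 20 and ends at 26. MnO2 would oxidise the allylic alcohol to the enedione F6. Luche reduction (NaBH4, CeCl3, MeOH, −78 °C) should reduce the less hindered ring-A carbonyl from the face opposite the axial angular methyl to the cis alcohol F7. Steglich esterification (DCC, DMAP, CH2Cl2) with 25 would then give 26 with retention. This sequence converges both carbinol epimers of 20.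

Further compounds
F1 | step 8 | Simmons–Smith adduct of 13 across the siloxy-bearing double bond (siloxycyclopropane; either face) | CC(C)(C)[Si](C)(C)O[C@@H]1C=CC2=CC3(O[Si](C)(C)C)CC3[C@]2(C)[C@H]1C
F2 | step 8 | 6-[(tert-butyldimethylsilyl)oxy]-4-chloro-4a,5-dimethyl-4,4a,5,6-tetrahydronaphthalen-2(3H)-one (both C4 epimers) | CC(C)(C)[Si](C)(C)O[C@@H]1C=CC2=CC(=O)CC(Cl)[C@]2(C)[C@H]1C
F3 | step 8 | (4aR,5R,6R)-6-[(tert-butyldimethylsilyl)oxy]-4a,5-dimethyl-5,6-dihydronaphthalen-2(4aH)-one | CC(C)(C)[Si](C)(C)O[C@@H]1C=CC2=CC(=O)C=C[C@]2(C)[C@H]1C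
F4 | step 8 | 6-[(tert-butyldimethylsilyl)oxy]-3-(2-hydroxypropan-2-yl)-4a,5-dimethyl-4,4a,5,6-tetrahydronaphthalen-2(3H)-one (both C3 epimers) | CC(C)(C)[Si](C)(C)O[C@@H]1C=CC2=CC(=O)C(C(C)(C)O)C[C@]2(C)[C@H]1C
F5 | step 4 | tert-butyl{[7,8-dimethyl-8-(prop-2-yn-1-yl)-2,3-dioxabicyclo[2.2.2]oct-5-en-1-yl]oxy}dimethylsilane, peroxide bridge anti to the methyl groups | CC(C)(C)[Si](C)(C)O[C@@]12C=C[C@@H](OO1)[C@H](C)[C@@]2(C)CC#C
F6 | step 15 | (4aR,5R)-4a,5-dimethyl-3-(propan-2-ylidene)-4,4a-dihydronaphthalene-2,6(3H,5H)-dione | O=C1C=CC2=CC(=O)C(=C(C)C)C[C@]2(C)[C@H]1C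
F7 | step 15 | (4aR,5R,6S)-6-hydroxy-4a,5-dimethyl-3-(propan-2-ylidene)-4,4a,5,6-tetrahydronaphthalen-2(3H)-one | O[C@H]1C=CC2=CC(=O)C(=C(C)C)C[C@]2(C)[C@H]1C
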